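**Retrosynthetic overview** (benzofuran numbering: O1, C2, C3, C3a, C4–C7, C7a)
1. Target 22 ⇐ 21 by cleavage of the aryl TIPS ether at O6; ring A (the benzene ring) is bought with 2,4-dihydroxybenzaldehyde 1.
2. 21 ⇐ 2-formylaryl ester 12 + chiral 2-methylallyl sulfonium salt 17 in one operation: ylide addition forms C2–C3, a 1,5 O→O acyl shift carries the side-chain ester from O1 to the new oxygen on C3, and ring B (the dihydrofuran) is closed last by the O1–C2 bond.
3. Enabling feature: O1 and the ester oxygen on C3 are linked through C7a–C3a–C3, so the acyl group can be relayed through a six-membered transition state. C2 is an allylic carbon next to the isopropenyl group, so it can enter as a sulfonium-ylide carbon that is first the nucleophile toward C3 and then the electrophile toward O1.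
4. 12 ⇐ phenol 5 (from 1 by O6 silylation, C5 iodination, Stille acetylation) + acid 11 (from crotonaldehyde 6 via (Z)-2-iodobut-2-en-1-ol and carboxylation with retention); 17 ⇐ (2S,5S)-hexane-2,5-diol 13 + 3-bromo-2-methylprop-1-ene 16.

Key step: step 12

Assumption: the 2-methylallyl ylide of (2R,5R)-2,5-dimethylthiolane is taken to add to aryl aldehydes with the facial sense that leads to (S,S)-configured trans-oxiranes; should the opposite sense be found, the (2S,5S)-sulfide from (2R,5R)-hexane-2,5-diol is used instead, all else unchanged.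

**Route**

Step 1
Reactants: 1 2,4-dihydroxybenzaldehyde
Product: 2 2-hydroxy-4-[(triisopropylsilyl)oxy]benzaldehyde
Conditions: TIPSCl (1.05 equiv), imidazole, CH2Cl2, 0 °C
Reagents that add atoms: triisopropylsilyl chloride, CC(C)[Si](Cl)(C(C)C)C(C)C
Why: Chemoselective O-silylation, because the 2-OH is tied up in a hydrogen bond to the formyl group and only the free 4-OH (the later O6) should react.

Step 2
Reactants: 2 2-hydroxy-4-[(triisopropylsilyl)oxy]benzaldehyde
Product: 3 2-hydroxy-5-iodo-4-[(triisopropylsilyl)oxy]benzaldehyde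
Conditions: NIS (1.05 equiv), TsOH·H2O (5 mol %), MeCN, 0 °C to rt
Reagents that add atoms: N-iodosuccinimide, O=C1CCC(=O)N1I
Why: Electrophilic aromatic iodination, directed to C5 (para to the free phenol, ortho to the silyl ether) because the only other activated position lies between both oxygens and is shielded by the TIPS group.

Step 3
Reactants: 3 2-hydroxy-5-iodo-4-[(triisopropylsilyl)oxy]benzaldehyde
Product: 5 5-acetyl-2-hydroxy-4-[(triisopropylsilyl)oxy]benzaldehyde, via enol ether 4 (not isolated)
Conditions: tributyl(1-ethoxyvinyl)stannane (1.3 equiv), PdCl2(PPh3)2 (5 mol %), 1,4-dioxane, 90 °C; then 1 M HCl, THF, rt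
Reagents that add atoms: tributyl(1-ethoxyvinyl)stannane, CCOC(=C)[Sn](CCCC)(CCCC)CCCC; water, O
Why: Stille coupling with an acetyl-anion equivalent followed by mild hydrolysis of the aryl enol ether to the methyl ketone, both of which the free phenol, the aldehyde and the aryl TIPS ether should tolerate.

Step 4
Reactants: 6 (E)-but-2-enal
Product: 7 (Z)-2-iodobut-2-enal
Conditions: I2 (1.5 equiv), K2CO3, DMAP (20 mol %), THF/H2O 1:1, rt
Reagents that add atoms: iodine, II
Why: α-Iodination of an enal by amine conjugate addition, iodination of the enolate and elimination (Morita–Baylis–Hillman-type manifold), which should give the more stable isomer with iodine cis to the methyl group.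

Step 5
Reactants: 7 (Z)-2-iodobut-2-enal
Product: 8 (Z)-2-iodobut-2-en-1-ol
Conditions: NaBH4, CeCl3·7H2O, MeOH, 0 °C
Reagents that add atoms: none
Why: Luche 1,2-reduction of the enal, which leaves the alkene geometry and the C–I bond untouched.

Step 6
Reactants: 8 (Z)-2-iodobut-2-en-1-ol
Product: 10 (2Z)-2-(hydroxymethyl)but-2-enoic acid, via dilithio species 9 (not isolated)
Conditions: t-BuLi (3.1 equiv), Et2O, −78 °C; CO2 (g), −78 to 0 °C; 1 M HCl
Reagents that add atoms: carbon dioxide, O=C=O
Why: Iodine–lithium exchange on the lithium alkoxide and carboxylation; alkenyllithiums hold their configuration at −78 °C, so the carboxyl group should replace iodine with retention and end up cis to the methyl group (the angelate-type Z geometry of the target).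

Step 7
Reactants: 10 (2Z)-2-(hydroxymethyl)but-2-enoic acid
Product: 11 (2Z)-2-[(acetyloxy)methyl]but-2-enoic acid
Conditions: Ac2O (1.3 equiv), pyridine, CH2Cl2, 0 °C to rt; then H2O
Reagents that add atoms: acetic anhydride, CC(=O)OC(C)=O
Why: O-Acetylation of the primary allylic alcohol, with any mixed anhydride at the carboxyl group hydrolysed in the aqueous work-up.

Step 8
Reactants: 5 5-acetyl-2-hydroxy-4-[(triisopropylsilyl)oxy]benzaldehyde; 11 (2Z)-2-[(acetyloxy)methyl]but-2-enoic acid
Product: 12 4-acetyl-2-formyl-5-[(triisopropylsilyl)oxy]phenyl (2Z)-2-[(acetyloxy)methyl]but-2-enoate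
Conditions: EDC·HCl (1.3 equiv), DMAP (5 mol %), CH2Cl2, −10 to 0 °C
Reagents that add atoms: none
Why: Steglich esterification of the acidic phenol O1–H (para to acetyl, ortho to formyl), run cold and with little DMAP so that the Z enoate and the allylic acetate should survive, while the silylated O6 cannot compete.

Step 9
Reactants: 13 (2S,5S)-hexane-2,5-diol
Product: 14 (2S,5S)-hexane-2,5-diyl dimethanesulfonate
Conditions: MsCl (2.4 equiv), Et3N, CH2Cl2, 0 °C
Reagents that add atoms: methanesulfonyl chloride, CS(=O)(=O)Cl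
Why: O-Sulfonylation, which does not touch either stereocentre.

Step 10
Reactants: 14 (2S,5S)-hexane-2,5-diyl dimethanesulfonate
Product: 15 (2R,5R)-2,5-dimethylthiolane
Conditions: Na2S·9H2O, DMSO, rt; distillation
Reagents that add atoms: sodium sulfide, [Na+].[Na+].[S-2]
Why: Double SN2 displacement by sulfide (the second one 5-exo-tet) with inversion at both carbons, which should give the C2-symmetric trans-thiolane.

Step 11
Reactants: 15 (2R,5R)-2,5-dimethylthiolane; 16 3-bromo-2-methylprop-1-ene
Product: 17 (2R,5R)-2,5-dimethyl-1-(2-methylprop-2-en-1-yl)thiolan-1-ium tetrafluoroborate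
Conditions: AgBF4 (1.05 equiv), CH2Cl2, 0 °C to rt, dark
Reagents that add atoms: silver tetrafluoroborate, [Ag+].F[B-](F)(F)F
Why: S-Alkylation driven by precipitation of AgBr; the two lone pairs of the C2-symmetric sulfide are equivalent, so a single sulfonium salt should form.

Step 12
Reactants: 17 (2R,5R)-2,5-dimethyl-1-(2-methylprop-2-en-1-yl)thiolan-1-ium tetrafluoroborate; 12 4-acetyl-2-formyl-5-[(triisopropylsilyl)oxy]phenyl (2Z)-2-[(acetyloxy)methyl]but-2-enoate
Product: 21 (2S,3S)-5-acetyl-2-(prop-1-en-2-yl)-6-[(triisopropylsilyl)oxy]-2,3-dihydro-1-benzofuran-3-yl (2Z)-2-[(acetyloxy)methyl]but-2-enoate, via ylide 18 (not isolated), via anti-betaine 19 (not isolated), via phenoxide 20 (not isolated)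
Conditions: 17 (1.25 equiv), LiN(SiMe3)2 (1.2 equiv), THF, −78 °C; then 12 (1.0 equiv), −78 to 0 °C; aq. NH4Cl
Reagents that add atoms: none
Why: Proposed new method: the allylic sulfonium ylide 18 should add through its α-carbon to the aldehyde of 12 to give the lithium anti-betaine 19 (C2–C3 bond), whose alkoxide, held next to the ortho aryl ester, passes the acyl group from O1 to the C3 oxygen through a six-membered tetrahedral intermediate (downhill, alkoxide to acetyl-stabilised phenoxide), after which phenoxide 20 displaces the sulfide at the allylic C2 with inversion and closes the dihydrofuran ring B in a 5-exo-tet mode. The closest known reaction types are the asymmetric sulfonium-ylide epoxidation of aryl aldehydes (same betaine), the anionic O-to-O acyl shift in adducts of 2-acyloxybenzaldehydes, and the phenoxide ring closure in formal [4+1] annulations of sulfur ylides with ortho-quinone methides. C3 (S) is set in the C–C bond formation: the two methyl groups of the C2-symmetric thiolane fix the conformation and the open face of the ylide, and the anti mode of addition (aryl and isopropenyl apart, reinforced by the 2-methyl group of the ylide) ties the aldehyde face to it. C2 (S) then follows stereospecifically, because the single inversion of the anti-betaine places O1 where the oxirane oxygen of the usual trans-epoxide would sit, which is cis to the ester on C3. The step needs the acyl shift to outrun oxirane closure and aldehyde addition to outrun attack on the enoate or the aryl ester; lithium (chelation of alkoxide and ester C=O, slow closure of lithium betaines), the activated aryl ester and −78 °C are chosen to secure this. Because the acyl shift traps the betaine irreversibly, the cis to trans ratio of 21 should mirror the anti to syn selectivity of the addition.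

Step 13
Reactants: 21 (2S,3S)-5-acetyl-2-(prop-1-en-2-yl)-6-[(triisopropylsilyl)oxy]-2,3-dihydro-1-benzofuran-3-yl (2Z)-2-[(acetyloxy)methyl]but-2-enoate
Product: 22 (2S,3S)-5-acetyl-6-hydroxy-2-(prop-1-en-2-yl)-2,3-dihydro-1-benzofuran-3-yl (2Z)-2-[(acetyloxy)methyl]but-2-enoate
Conditions: HF·pyridine, pyridine, THF, 0 °C
Reagents that add atoms: none
Why: Fluoride-mediated cleavage of the aryl silyl ether under buffered, non-basic conditions, so that the freed phenol (para to the benzylic ester) is never a phenoxide that could expel the carboxylate, and the esters, the Z enoate and both stereocentres should be untouched.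

**Compound list**

1 | 2,4-dihydroxybenzaldehyde | O=Cc1ccc(O)cc1O | starting material
2 | 2-hydroxy-4-[(triisopropylsilyl)oxy]benzaldehyde | O=Cc1ccc(O[Si](C(C)C)(C(C)C)C(C)C)cc1O | intermediate
3 | 2-hydroxy-5-iodo-4-[(triisopropylsilyl)oxy]benzaldehyde | O=Cc1cc(I)c(O[Si](C(C)C)(C(C)C)C(C)C)cc1O | intermediate
4 | 5-(1-ethoxyethenyl)-2-hydroxy-4-[(triisopropylsilyl)oxy]benzaldehyde (enol ether) | CCOC(=C)c1cc(C=O)c(O)cc1O[Si](C(C)C)(C(C)C)C(C)C | intermediate
5 | 5-acetyl-2-hydroxy-4-[(triisopropylsilyl)oxy]benzaldehyde | CC(=O)c1cc(C=O)c(O)cc1O[Si](C(C)C)(C(C)C)C(C)C | intermediate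
6 | (E)-but-2-enal (crotonaldehyde) | C/C=C/C=O | starting material
7 | (Z)-2-iodobut-2-enal | C/C=C(\I)C=O | intermediate
8 | (Z)-2-iodobut-2-en-1-ol | C/C=C(\I)CO | intermediate
9 | lithium (E)-2-lithiobut-2-en-1-olate (dilithio species) | C/C=C(\[Li])CO[Li] | intermediate
10 | (2Z)-2-(hydroxymethyl)but-2-enoic acid | C/C=C(\C(=O)O)CO | intermediate
11 | (2Z)-2-[(acetyloxy)methyl]but-2-enoic acid | C/C=C(\C(=O)O)COC(C)=O | intermediate
12 | 4-acetyl-2-formyl-5-[(triisopropylsilyl)oxy]phenyl (2Z)-2-[(acetyloxy)methyl]but-2-enoate | CC(=O)c1cc(C=O)c(OC(=O)/C(=C\C)COC(C)=O)cc1O[Si](C(C)C)(C(C)C)C(C)C | intermediate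
13 | (2S,5S)-hexane-2,5-diol | C[C@H](O)CC[C@H](C)O | starting material
14 | (2S,5S)-hexane-2,5-diyl dimethanesulfonate | C[C@H](OS(C)(=O)=O)CC[C@H](C)OS(C)(=O)=O | intermediate
15 | (2R,5R)-2,5-dimethylthiolane | C[C@@H]1CC[C@@H](C)S1 | intermediate
16 | 3-bromo-2-methylprop-1-ene | C=C(C)CBr | starting material
17 | (2R,5R)-2,5-dimethyl-1-(2-methylprop-2-en-1-yl)thiolan-1-ium tetrafluoroborate | C[C@@H]1CC[C@@H](C)[S+]1CC(C)=C.F[B-](F)(F)F | intermediate
18 | 2-methylallyl ylide of (2R,5R)-2,5-dimethylthiolane | C[C@@H]1CC[C@@H](C)[S+]1[CH-]C(C)=C | intermediate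
19 | (1S,2R)-1-[5-acetyl-2-{[(2Z)-2-(acetoxymethyl)but-2-enoyl]oxy}-4-(triisopropylsilyloxy)phenyl]-2-[(2R,5R)-2,5-dimethylthiolan-1-ium-1-yl]-3-methylbut-3-en-1-olate (anti-betaine, lithium alkoxide) | C=C(C)[C@@H]([S+]1[C@H](C)CC[C@H]1C)[C@@H]([O-])c1cc(C(C)=O)c(O[Si](C(C)C)(C(C)C)C(C)C)cc1OC(=O)/C(=C\C)COC(C)=O | intermediate
20 | 4-acetyl-2-[(1S,2R)-1-{[(2Z)-2-(acetoxymethyl)but-2-enoyl]oxy}-2-[(2R,5R)-2,5-dimethylthiolan-1-ium-1-yl]-3-methylbut-3-en-1-yl]-5-(triisopropylsilyloxy)phenolate (lithium phenoxide) | C=C(C)[C@@H]([S+]1[C@H](C)CC[C@H]1C)[C@@H](OC(=O)/C(=C\C)COC(C)=O)c1cc(C(C)=O)c(O[Si](C(C)C)(C(C)C)C(C)C)cc1[O-] | intermediate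
21 | (2S,3S)-5-acetyl-2-(prop-1-en-2-yl)-6-[(triisopropylsilyl)oxy]-2,3-dihydro-1-benzofuran-3-yl (2Z)-2-[(acetyloxy)methyl]but-2-enoate (2,3-cis) | C=C(C)[C@@H]1Oc2cc(O[Si](C(C)C)(C(C)C)C(C)C)c(C(C)=O)cc2[C@@H]1OC(=O)/C(=C\C)COC(C)=O | intermediate
22 | (2S,3S)-5-acetyl-6-hydroxy-2-(prop-1-en-2-yl)-2,3-dihydro-1-benzofuran-3-yl (2Z)-2-[(acetyloxy)methyl]but-2-enoate (2,3-cis) | C=C(C)[C@@H]1Oc2cc(O)c(C(C)=O)cc2[C@@H]1OC(=O)/C(=C\C)COC(C)=O | target

**Step count and risks**

Total step count: 13. Longest linear sequence: 7 steps (steps 4, 5, 6, 7, 8, 12, 13, from crotonaldehyde 6).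

Steps most likely to fail:

1. Step 12 (proposed new method). The lithium betaine may close to the oxirane before the acyl group has moved, which leaves the acyl group on O1 and stops the cascade. Trapping of the syn-betaine as well may erode the cis selectivity, and the ylide may add to the enoate. Fallback with known chemistry, setting out from 5 and returning at 21:
 - 5 is silylated at O1 (TBSCl, imidazole, DMF) to 5-acetyl-2-[(tert-butyldimethylsilyl)oxy]-4-[(triisopropylsilyl)oxy]benzaldehyde F1.
 - Corey–Chaykovsky epoxidation with the ylide of 17 (KN(SiMe3)2, THF, −78 °C) should give the trans-oxirane 1-{4-[(tert-butyldimethylsilyl)oxy]-5-[(2S,3S)-3-(prop-1-en-2-yl)oxiran-2-yl]-2-[(triisopropylsilyl)oxy]phenyl}ethanone F2.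
 - Buffered fluoride (Bu4NF/AcOH, 1 equiv, THF, −20 °C) should cleave only the less hindered aryl TBS ether to give 1-{4-hydroxy-5-[(2S,3S)-3-(prop-1-en-2-yl)oxiran-2-yl]-2-[(triisopropylsilyl)oxy]phenyl}ethanone F3.
 - F3 is treated without isolation with Pd(PPh3)4 (5 mol %, THF, 0 °C). Zerovalent palladium ionises the vinyl oxirane with inversion, the alkoxide takes the phenol proton, and the phenoxide attacks the allyl terminus at C2 anti to the metal (Tsuji–Trost cycloetherification, 5-exo, net retention). This should give the cis alcohol 1-{(2S,3S)-3-hydroxy-2-(prop-1-en-2-yl)-6-[(triisopropylsilyl)oxy]-2,3-dihydro-1-benzofuran-5-yl}ethanone F4.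
 - Yamaguchi esterification of F4 with 11 (2,4,6-trichlorobenzoyl chloride, Et3N, DMAP cat., toluene, 0 °C to rt) then gives 21.

2. Step 8. Reversible conjugate addition of DMAP to the activated enoate may isomerise the Z double bond or expel the allylic acetate, and the DMAP adduct may attack the ortho formyl group. Fallback, setting out from 11 and returning at 12: the acid is converted into the isolable acyl fluoride (2Z)-2-[(acetyloxy)methyl]but-2-enoyl fluoride F5 (cyanuric fluoride, pyridine, CH2Cl2, −10 °C). F5 is added to the caesium phenoxide of 5 (Cs2CO3, MeCN, 0 °C), an uncatalysed phenoxide acylation in which no nucleophilic amine meets the enoate.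

3. Step 6. Protonation of the dilithio species by adventitious acid, loss of alkene geometry on warming, or incomplete capture by CO2 may lower the return of acid. Fallback, setting out from 8 and returning at 10: palladium-catalysed methoxycarbonylation of the alkenyl iodide with retention (Pd(OAc)2, PPh3, CO 1 atm, Et3N, MeOH, 50 °C) gives methyl (2Z)-2-(hydroxymethyl)but-2-enoate F6. Saponification (LiOH, THF/H2O, 0 °C) then gives 10.

Further compounds
F1 | step 12 | 5-acetyl-2-[(tert-butyldimethylsilyl)oxy]-4-[(triisopropylsilyl)oxy]benzaldehyde | CC(=O)c1cc(C=O)c(O[Si](C)(C)C(C)(C)C)cc1O[Si](C(C)C)(C(C)C)C(C)C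
F2 | step 12 | 1-{4-[(tert-butyldimethylsilyl)oxy]-5-[(2S,3S)-3-(prop-1-en-2-yl)oxiran-2-yl]-2-[(triisopropylsilyl)oxy]phenyl}ethanone | CC(=O)c1cc([C@@H]2O[C@H]2C(C)=C)c(O[Si](C)(C)C(C)(C)C)cc1O[Si](C(C)C)(C(C)C)C(C)C
F3 | step 12 | 1-{4-hydroxy-5-[(2S,3S)-3-(prop-1-en-2-yl)oxiran-2-yl]-2-[(triisopropylsilyl)oxy]phenyl}ethanone | CC(=O)c1cc([C@@H]2O[C@H]2C(C)=C)c(O)cc1O[Si](C(C)C)(C(C)C)C(C)C
F4 | step 12 | 1-{(2S,3S)-3-hydroxy-2-(prop-1-en-2-yl)-6-[(triisopropylsilyl)oxy]-2,3-dihydro-1-benzofuran-5-yl}ethanone | C=C(C)[C@@H]1Oc2cc(O[Si](C(C)C)(C(C)C)C(C)C)c(C(C)=O)cc2[C@@H]1O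
F5 | step 8 | (2Z)-2-[(acetyloxy)methyl]but-2-enoyl fluoride | C/C=C(\C(F)=O)COC(C)=O
F6 | step 6 | methyl (2Z)-2-(hydroxymethyl)but-2-enoate | C/C=C(\C(=O)OC)CO
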